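**Strategy.** The side chain is cut between C1' and C2'. In the quinone ring (C1=O lies between the two methoxy-bearing carbons), C1' sits on C3 next to the C4 carbonyl. C1' and O4 are therefore the two ends of a 1-oxadiene (C1'=C3–C4=O) in the ortho-quinone methide tautomer of a 3-methylquinone, and the C3' ketone corresponds to a ketal carbon. One cycloaddition of this tautomer with the methyl enol ether of 3',4'-dimethoxyacetophenone forms C1'–C2' and O4–C3' and gives a chromanol. Oxidation then reopens the temporary pyran ring to quinone plus ketone. The precursors are 2,6-dimethoxy-3-methyl-1,4-benzoquinone (3) and 1,2-dimethoxy-4-(1-methoxyethenyl)benzene (7).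

Key step: step 4

Remark: evelynin has no stereocentre and is achiral, so no enantiocontrol is needed; the only stereocentre on the route (the ketal carbon of 9 and 10) forms as a racemate and is removed in step 5.

Remark: atom mapping confirms that oxidation of 1 at its free ring carbon can only give the 2,6-dimethoxy-3-methyl isomer 3, and that the tautomer carrying the hydrogen on O1 leads to the 6-hydroxy-5,7-dimethoxy pattern of 9, so no structure needed correction.

Step 1
Reactants: 1 2,4,6-trimethoxytoluene
Product: 3 2,6-dimethoxy-3-methyl-1,4-benzoquinone, via 2,4,6-trimethoxy-3-methylphenol 2 (not isolated)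
Conditions: 30% aq. H2O2 (2.5 equiv), HCO2H, 25–30 °C
Reagents that add atoms: hydrogen peroxide, OO (acting as performic acid, O=COO, formed in situ)
Why: Performic acid should hydroxylate the free ring position of this symmetric, strongly activated arene (electrophilic aromatic hydroxylation) and then oxidise the resulting para-methoxyphenol 2 to the para-quinone with loss of methanol (oxidative demethylation), the reaction type that turns other trimethoxytoluenes into dimethoxy(methyl)benzoquinones; the two free positions of 1 are equivalent, so only one quinone isomer can form.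

Step 2
Reactants: 4 3',4'-dimethoxyacetophenone; 5 trimethyl orthoformate
Product: 6 4-(1,1-dimethoxyethyl)-1,2-dimethoxybenzene
Conditions: HC(OMe)3 (3 equiv), p-TsOH·H2O (1 mol%), MeOH, 50 °C; NaOMe quench, evaporate
Reagents that add atoms: trimethyl orthoformate, COC(OC)OC; methanol, CO
Why: Acid-catalysed dimethyl ketal formation of an aryl methyl ketone should go to completion because the orthoformate removes the water of reaction as methyl formate, and the aryl ethers are inert to these conditions.

Step 3
Reactants: 6 4-(1,1-dimethoxyethyl)-1,2-dimethoxybenzene
Product: 7 1,2-dimethoxy-4-(1-methoxyethenyl)benzene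
Conditions: TMSOTf (1.2 equiv), i-Pr2NEt (1.5 equiv), CH2Cl2, −20 °C → rt; filtration through basic alumina
Reagents that add atoms: none
Why: Silyl triflate-mediated elimination of methanol from a dimethyl ketal: TMSOTf ionises the ketal to an aryl-stabilised methoxycarbenium ion and the hindered amine removes a methyl proton, so the acid-labile α-methoxystyrene is formed and kept under basic conditions throughout.

Step 4
Reactants: 3 2,6-dimethoxy-3-methyl-1,4-benzoquinone; 7 1,2-dimethoxy-4-(1-methoxyethenyl)benzene
Product: 9 racemic 2-(3,4-dimethoxyphenyl)-2,5,7-trimethoxychroman-6-ol, via hydroxy ortho-quinone methide tautomer 8 (not isolated)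
Conditions: 7 (4 equiv), i-Pr2NEt (0.5 equiv), 4 Å MS, PhMe, 90 °C, Ar, dark; 3 added over 6 h; Et3N-deactivated silica
Reagents that add atoms: none
Why: The hindered amine reversibly moves a proton from the C3 methyl group of 3 (vinylogous to C1=O) to O1, which keeps a small stationary amount of the hydroxy ortho-quinone methide 8 in solution; its C1'H2=C3–C4=O unit is an electron-poor 1-oxadiene. Enol ether 7 adds across this unit in an inverse-electron-demand hetero-Diels–Alder reaction, the nucleophilic CH2 terminus (C2') bonding to C1' and O4 bonding to the methoxy- and aryl-stabilised carbon C3', and the gain of aromaticity in the hydroquinone monoether 9 should make the addition irreversible. The closest known reaction type is the amine- or heat-induced tautomerisation of alkyl-1,4-benzoquinones to ortho-quinone methides followed by their [4+2] trapping with enol ethers or styrenes to give chromans. The dihydropyran ring of the chroman is closed as a six-membered ring by this intermolecular, asynchronous [4+2] cycloaddition, which forms the C1'–C2' and O4–C3' bonds in one operation. The ketal carbon C2 of 9 is the only new stereocentre; no element controls it, it forms as a racemate, and this is harmless because step 5 converts it into the carbonyl carbon. Regioselectivity (2-aryl-2-methoxychroman, not the 3-substituted isomer) follows from the matched polarisation of 8 and 7 and from the single alkyl group of 3, which allows only one quinone methide, while chemoselectivity rests on the excess of 7 and the slow addition of 3 (against dimerisation of 8), on a tertiary hindered base that cannot displace the vinylogous-ester methoxy groups, and on dry, acid-free conditions that preserve 7 and the ketal.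

Step 5
Reactants: 9 racemic 2-(3,4-dimethoxyphenyl)-2,5,7-trimethoxychroman-6-ol
Product: 11 evelynin, via ring-opened quinone methyl hemiketal 10 (not isolated)
Conditions: CAN (2.2 equiv), MeCN–H2O (4:1), 0 °C
Reagents that add atoms: water, O
Why: Two-electron oxidation of the para-alkoxyphenol (the chromanol-to-quinone oxidation used to open tocopherol-type chromans) should give the quinone with cleavage of the O1–C2 bond, and the hemiketal 10 formed with water collapses to the aryl ketone with loss of methanol, which also removes the stereocentre; the acyl-deactivated veratrole ring should not be attacked by cerium(IV) at 0 °C.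

**Compound list**

1 | 2,4,6-trimethoxytoluene | Cc1c(OC)cc(OC)cc1OC | starting material
2 | 2,4,6-trimethoxy-3-methylphenol | Cc1c(OC)cc(OC)c(O)c1OC | intermediate (not isolated)
3 | 2,6-dimethoxy-3-methyl-1,4-benzoquinone | COC1=CC(=O)C(C)=C(OC)C1=O | intermediate
4 | 3',4'-dimethoxyacetophenone | CC(=O)c1ccc(OC)c(OC)c1 | starting material
5 | trimethyl orthoformate | COC(OC)OC | starting material
6 | 4-(1,1-dimethoxyethyl)-1,2-dimethoxybenzene | COc1ccc(cc1OC)C(C)(OC)OC | intermediate
7 | 1,2-dimethoxy-4-(1-methoxyethenyl)benzene | COC(=C)c1ccc(OC)c(OC)c1 | intermediate
8 | 4-hydroxy-3,5-dimethoxy-6-methylidenecyclohexa-2,4-dien-1-one (hydroxy ortho-quinone methide tautomer of 3) | C=C1C(=O)C=C(OC)C(O)=C1OC | intermediate (not isolated)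
9 | 2-(3,4-dimethoxyphenyl)-2,5,7-trimethoxychroman-6-ol, racemic | COc1cc2OC(OC)(CCc2c(OC)c1O)c1ccc(OC)c(OC)c1 | intermediate
10 | 3-[3-(3,4-dimethoxyphenyl)-3-hydroxy-3-methoxypropyl]-2,6-dimethoxy-1,4-benzoquinone, racemic | COC1=CC(=O)C(CCC(O)(OC)c2ccc(OC)c(OC)c2)=C(OC)C1=O | intermediate (not isolated)
11 | evelynin, 3-[3-(3,4-dimethoxyphenyl)-3-oxopropyl]-2,6-dimethoxy-1,4-benzoquinone (achiral) | COC1=CC(=O)C(CCC(=O)c2ccc(OC)c(OC)c2)=C(OC)C1=O | target

Total step count: 5.
Longest linear sequence: 4 steps (4 → 6 → 7 → 9 → 11; the quinone branch 1 → 3 joins at step 4).

**Steps most likely to fail**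

Step 4. The tautomerisation may be too slow on this electron-rich quinone for the quinone methide to reach a useful stationary concentration. Once formed, the quinone methide may also be intercepted by a second molecule of quinone or quinone methide faster than by the enol ether. Thermal loss of the enol ether and redox exchange between product and unreacted quinone would erode the material balance further. The fallback sets out from ketone 4 and comes back to the route at target 11. Claisen–Schmidt condensation of 4 with 2,3,4,6-tetramethoxybenzaldehyde F1 (purchased, or obtained by Vilsmeier–Haack formylation of 1,2,3,5-tetramethoxybenzene) under KOH in MeOH should give (E)-1-(3,4-dimethoxyphenyl)-3-(2,3,4,6-tetramethoxyphenyl)prop-2-en-1-one F2. Hydrogenation of the alkene (H2, Pd/C, EtOAc, stopped after one equivalent) should give 1-(3,4-dimethoxyphenyl)-3-(2,3,4,6-tetramethoxyphenyl)propan-1-one F3. Cerium(IV) ammonium nitrate in aqueous MeCN should then oxidise the only para-dimethoxy pair of the tetramethoxy ring (C3/C6) to the quinone 11, the acylated veratrole ring being deactivated.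

Step 1. Over-oxidation of the very electron-rich ring (ipso attack at the methyl-bearing carbon, ring cleavage, epoxidation of the quinone) may compete with hydroxylation at the free position. The fallback sets out from 1 and comes back at phenol 2, which is isolated here, and then at quinone 3. Vilsmeier–Haack formylation of 1 (POCl3, DMF) can only occur at the free ring carbon and should give 2,4,6-trimethoxy-3-methylbenzaldehyde F4. Baeyer–Villiger oxidation (mCPBA, CH2Cl2) should give 2,4,6-trimethoxy-3-methylphenyl formate F5, and methanolysis (K2CO3, MeOH) should release phenol 2. Oxidation of this para-methoxyphenol under mild, defined conditions (PhI(OAc)2, MeCN–H2O, 0 °C) should give 3.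

Step 3. The enol ether may be lost by hydrolysis back to the ketone during work-up or purification, or by cationic oligomerisation if traces of acid remain. The fallback sets out from 4 and comes back at 11. Silylation of 4 (TBSOTf, Et3N, CH2Cl2, 0 °C) should give tert-butyl{[1-(3,4-dimethoxyphenyl)ethenyl]oxy}dimethylsilane F6 in one basic step, a dienophile that tolerates chromatography. Used in place of 7 under the conditions of step 4, it should give racemic 2-(tert-butyldimethylsilyloxy)-2-(3,4-dimethoxyphenyl)-5,7-dimethoxychroman-6-ol F7. The oxidation of step 5 should convert F7 into 11 with loss of the silanol.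

**Further compounds**

F1 | step 4 | 2,3,4,6-tetramethoxybenzaldehyde | COc1cc(OC)c(C=O)c(OC)c1OC
F2 | step 4 | (E)-1-(3,4-dimethoxyphenyl)-3-(2,3,4,6-tetramethoxyphenyl)prop-2-en-1-one | COc1cc(OC)c(/C=C/C(=O)c2ccc(OC)c(OC)c2)c(OC)c1OC
F3 | step 4 | 1-(3,4-dimethoxyphenyl)-3-(2,3,4,6-tetramethoxyphenyl)propan-1-one | COc1cc(OC)c(CCC(=O)c2ccc(OC)c(OC)c2)c(OC)c1OC
F4 | step 1 | 2,4,6-trimethoxy-3-methylbenzaldehyde | Cc1c(OC)cc(OC)c(C=O)c1OC
F5 | step 1 | 2,4,6-trimethoxy-3-methylphenyl formate | Cc1c(OC)cc(OC)c(OC=O)c1OC
F6 | step 3 | tert-butyl{[1-(3,4-dimethoxyphenyl)ethenyl]oxy}dimethylsilane | C=C(O[Si](C)(C)C(C)(C)C)c1ccc(OC)c(OC)c1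
F7 | step 3 | 2-(tert-butyldimethylsilyloxy)-2-(3,4-dimethoxyphenyl)-5,7-dimethoxychroman-6-ol, racemic | COc1cc2OC(O[Si](C)(C)C(C)(C)C)(CCc2c(OC)c1O)c1ccc(OC)c(OC)c1
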